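Abietane numbering is used for all ring B and ring C compounds: ring B = C5, C6, C7, C8, C9, C10; ring C = C8, C9, C11, C12, C13, C14; C20 is the methyl on C10, C1–C3 the chain on C10, C4 (with C18 and C19) the isopropenyl carbon on C5.

## The problem

The target is a 3,4-seco-abietane. Ring A is opened, so C10 carries the C1–C3 propanoic acid chain and C5 the isopropenyl group. Ring B is a 1-tetralone (C7 ketone) fused through C8–C9 to a hexasubstituted ring C with hydroxyls at C11 and C14, a methoxy group at C12 and isopropyl at C13.

There are two adjacent stereocentres: the quaternary benzylic C10 (S) and the tertiary C5 (S), with the isopropenyl group cis to the C20 methyl. The C5 hydrogen is not acidic, so C5 cannot be corrected by equilibration and must be set kinetically. The two alkyl groups on C10 (methyl and a primary chain) differ little in size, so a step that must tell them apart needs a device other than bulk. No third stereocentre exists to relay information, so the absolute sense has to come from a reagent or an auxiliary.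

The fragile groups are the hydroquinone (oxidised easily, above all in base), the isopropenyl group (which excludes hydrogenolysis and strong acids late in the route) and the free acid. The three ring C oxygens must also end up differentiated.

Two features make the key step possible. First, carbonyl carbon C7 and quaternary C10 sit on the adjacent ring C carbons C8 and C9 and are joined through C6–C5. Ring B is therefore the cycloadduct of a hydroxy-ortho-quinodimethane, available from an ortho-alkyl benzaldehyde, with a C5=C6 alkene. Second, O11 lies peri to C10, so C3 can be held on O11 in a seven-membered ether, which decides which C10 substituent points outward in that diene.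

## Retrosynthesis

**25 to 23.** No skeletal bond is cut. The hydroquinone of 25 is taken back to quinone acid 24, and the acid to the primary alcohol of quinone 23. The hydroquinone is the most oxidisable group, so it is made last by mild reduction and never meets base or an oxidant. The forward steps must oxidise a primary alcohol beside an isopropenyl group and then reduce the quinone without touching the C7 ketone.

**23 to 22.** The C11 carbonyl oxygen and the C3 hydroxyl of 23 are rejoined as one ether oxygen, and the C14 carbonyl becomes a methyl ether, giving tetralone 22. Because O11 and O14 are para, one oxidative dealkylation unmasks both, leaves the C12 methyl ether in place and releases the chain. A tris-methyl ether with a free ester chain would need the same oxidation but would leave the chain untied during the key step. A lactone tether would not survive a titanium alkoxide. The forward reaction must be para-selective and spare the isopropenyl group.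

**22 to 20.** A methoxycarbonyl group is added at C6 and the C7 ketone is reduced to the carbinol, through β-keto ester 21 to hydroxy ester 20. This restores the cycloadduct pattern. The ester is the activating and regiodirecting group of the dienophile, and its removal (oxidation, then dealkoxycarbonylation) is dependable. The tail must not disturb C5, which is not enolisable.

**20 to 15 and 18.** The C5–C10 and C6–C7 bonds are cut, opening ring B to aldehyde 15 and dienoate 18.

- This single cut removes the ring and all stereocentres of the target, and leaves an achiral dienophile and an aldehyde whose one stereocentre is erased on enolisation.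
- Cutting C5–C6 or C9–C10 instead would leave the quaternary centre to be made on its own.
- Dienoate 18 already carries C4, C18 and C19, so no bond has to be made later at crowded C5.
- The forward reaction must give the ester next to the carbinol, endo addition, the chain outward in the dienol, and one face.

**18 to 16 and 17.** The C5=C6 double bond is cut by an E-selective phosphonate olefination of methacrolein 16 with phosphonoacetate 17.

**15 to 14.** The C7–C8 bond is cut. Benzoxepine 14 has a single free arene position, ortho and para to methoxy groups, so electrophilic formylation has no regiochemical choice.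

**14 to 9 and 10.** The O–C3 bond of the oxepine is cut to chloro phenol 13, and the benzylic hydrogen at C10 is traced to the carbinol of 12. The C9–C10 bond of 12 is then cut to the methoxymethyl ether 9 and 5-chloropentan-2-one 10. Electrophilic chemistry would attack C8, the more activated position, whereas the methoxymethoxy group directs metalation to C9. The forward sequence is addition, ionic deoxygenation with loss of the acetal, and ring closure.

**9 to 1 and 2.** The C11–O bond is cut (phenol 8 from arene 5 by metalation, borylation and oxidation). The C13–C15 bond is cut (5 from carbinol 4, made from 1,3-dimethoxybenzene 1 and acetone 2). Both metalations occur at positions fixed by the methoxy groups.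

## Roads not taken

**Alternative 1:** The cut is at C4–C5 and C1–C10. An isopropenyl nucleophile would add to C5 of the chiral 1-naphthyloxazoline A2, and the aza-enolate would be allylated at C10 to give the dihydronaphthalene A1.

- Merits: both stereocentres are set in one operation. Trans addition places the isopropenyl group cis to the oxazoline carbon, the future C20 methyl, which is the correct relationship. The absolute sense comes from a covalent auxiliary. In stereocontrol this road is better founded than a ligand-controlled photoreaction.
- Weak points: A2 is a hexasubstituted, tetra-oxygenated naphthalene that is long to make. Its oxazoline sits peri to the C11 methoxy group and is twisted out of conjugation on an electron-rich ring, which lowers the electrophilicity of C5.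
- Weak points after the key step: the oxazoline carbon must be reduced by three oxidation levels to a methyl group beside two alkenes and an enol ether. The allyl group must be oxidised to the acid without touching the isopropenyl group. The enol ether must be hydrolysed and ring C unmasked.
- Comparison: the chosen plan sets against the better stereocontrol a much shorter tail. Ring B arrives with every carbon at or next to its final oxidation level, and the ether tether fixes the relative configuration.

**Alternative 2:** The cut is at C8–C14, with ring C built last. Thermolysis of the 4-hydroxycyclobutenone A4 would open it to a vinylketene, which closes by 6π electrocyclisation to the hydroquinone A3.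

- Merits: the hexasubstituted ring C appears with complete regiocontrol, with O11 and O14 free and O12 methylated, under neutral thermal conditions and without protecting groups. On this point the road is better than the chosen plan, which needs eight steps to the arene and an oxidative unmasking.
- Weak points: the key step creates no stereocentre. C5 and C10 must already be present, enantiopure, in the hindered ring B alkenyl-metal fragment from which A4 is built, and that vicinal quaternary–tertiary pair is the hard part of the molecule.
- Weak points after the key step: C7 is still a methylene in A3. It must be oxidised late, next to a free hydroquinone and beside the allylic C–H bonds of the isopropenyl group. The silyl ether must also be taken to the acid.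
- Comparison: the chosen plan sets against the cleaner arene construction the fact that its key step makes ring B, both stereocentres and the C7 oxygen together.

**Alternative 3:** The cut is at C5–C6. The aldehyde carbon of the aryl glyoxal A6 would add to the 2-methylprop-1-enyl group on C10 in an intramolecular carbonyl-ene reaction, giving the 6-hydroxy-1-tetralone A5.

- Merits: ring B and the isopropenyl group form together, so no diene has to be carried. The C7 ketone is present from the start, no light is needed, and the tail (removal of the C6 hydroxyl) is one step shorter than the removal of the ester and carbinol in the chosen plan.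
- Weak points: A6 needs an enantiopure quaternary C10 bearing methyl, chain, alkenyl and a doubly ortho-substituted aryl group, which the key step does not help to make. C5 is set relative to C10 by a transition state that must distinguish the methyl group from the chain. The acid needed for the ene reaction also threatens the isopropenyl group it produces.
- Comparison: the chosen plan erases C10 on enolisation, so a racemic aldehyde suffices, and sets C5 and C10 together by the geometry of a cycloaddition.

Key step: step 10

Remark on the chemistry (assumption): the complex made from Ti(OiPr)4 and (R,R)-TADDOL, (4R,5R)-2,2-dimethyl-α,α,α',α'-tetraphenyl-1,3-dioxolane-4,5-dimethanol, is assumed to direct the dienoate to the face that gives the (5S,6R,7R,10S) adduct. If the sense is the opposite, the (S,S)-ligand is used with no other change.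

## Route

Step 1
Reactants: 1 1,3-dimethoxybenzene; 2 acetone
Product: 4 2-(2,6-dimethoxyphenyl)propan-2-ol, via 2,6-dimethoxyphenyllithium 3 (not isolated)
Conditions: nBuLi, THF, 0 °C to rt; acetone, −78 °C to rt; H2O
Reagents that add atoms: none
Why: Directed ortho-lithiation at the carbon between the two methoxy groups, followed by 1,2-addition to acetone; both ethers direct to the same site, so the position is unambiguous.

Step 2
Reactants: 4 2-(2,6-dimethoxyphenyl)propan-2-ol
Product: 5 1,3-dimethoxy-2-(propan-2-yl)benzene
Conditions: Et3SiH, CF3CO2H, CH2Cl2, 0 °C to rt
Reagents that add atoms: none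
Why: Ionic hydrogenation; the tertiary benzylic cation, stabilised by two ortho methoxy groups, is trapped by hydride from the silane, and excess silane suppresses arene alkylation by the cation.

Step 3
Reactants: 5 1,3-dimethoxy-2-(propan-2-yl)benzene
Product: 8 2,4-dimethoxy-3-(propan-2-yl)phenol, via aryllithium 6 (not isolated), via dimethyl arylboronate 7 (not isolated)
Conditions: nBuLi, TMEDA, Et2O, 0 °C to rt; B(OMe)3, −78 °C to rt; H2O2, AcOH, 0 °C
Reagents that add atoms: hydrogen peroxide, OO; trimethyl borate, COB(OC)OC (its atoms stay only in intermediate 7)
Why: Directed ortho-metalation next to a methoxy group (the two free ortho positions are equivalent by symmetry), borylation and oxidative carbon-to-oxygen migration of the aryl group give the phenol in one flask. This oxygen becomes O11.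

Step 4
Reactants: 8 2,4-dimethoxy-3-(propan-2-yl)phenol
Product: 9 1,3-dimethoxy-4-(methoxymethoxy)-2-(propan-2-yl)benzene
Conditions: NaH, MOMCl, THF, 0 °C to rt
Reagents that add atoms: chloromethyl methyl ether, COCCl
Why: Williamson O-alkylation of the phenoxide; the methoxymethyl ether protects O11 and is the strongest ortho-director on the ring for the next step.

Step 5
Reactants: 9 1,3-dimethoxy-4-(methoxymethoxy)-2-(propan-2-yl)benzene; 10 5-chloropentan-2-one
Product: 12 racemic 5-chloro-2-[3,5-dimethoxy-2-(methoxymethoxy)-4-(propan-2-yl)phenyl]pentan-2-ol, via aryllithium 11 (not isolated)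
Conditions: nBuLi, THF, 0 °C; LaCl3·2LiCl, 5-chloropentan-2-one, −78 °C; AcOH, −78 °C
Reagents that add atoms: none
Why: Directed ortho-metalation; the methoxymethoxy group outranks methoxy, so lithiation goes to C9 and not to C8. The aryllithium adds to the ketone, with LaCl3·2LiCl favouring addition over enolisation, and the cold quench keeps the primary chloride.

Step 6
Reactants: 12 racemic 5-chloro-2-[3,5-dimethoxy-2-(methoxymethoxy)-4-(propan-2-yl)phenyl]pentan-2-ol
Product: 13 racemic 6-(5-chloropentan-2-yl)-2,4-dimethoxy-3-(propan-2-yl)phenol
Conditions: Et3SiH, CF3CO2H, CH2Cl2, 0 °C to rt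
Reagents that add atoms: none
Why: Ionic hydrogenation of the tertiary benzylic carbinol; the acid also cleaves the methoxymethyl acetal, and the silane reduces the methoxymethyl cation to dimethyl ether so that it cannot attack the free arene position. C10 is formed racemic, which is of no consequence because step 10 planarises it.

Step 7
Reactants: 13 racemic 6-(5-chloropentan-2-yl)-2,4-dimethoxy-3-(propan-2-yl)phenol
Product: 14 racemic 7,9-dimethoxy-5-methyl-8-(propan-2-yl)-2,3,4,5-tetrahydro-1-benzoxepine
Conditions: K2CO3, NaI (cat.), DMF (0.01 M), 70 °C, Ar
Reagents that add atoms: none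
Why: Intramolecular Williamson etherification (7-exo-tet) of the phenoxide on the primary halide; high dilution and iodide catalysis favour ring closure over oligomerisation, and both ortho positions are blocked, so only O-alkylation is possible.

Step 8
Reactants: 14 racemic 7,9-dimethoxy-5-methyl-8-(propan-2-yl)-2,3,4,5-tetrahydro-1-benzoxepine
Product: 15 racemic 7,9-dimethoxy-5-methyl-8-(propan-2-yl)-2,3,4,5-tetrahydro-1-benzoxepine-6-carbaldehyde
Conditions: Cl2CHOMe, TiCl4, CH2Cl2, −78 to 0 °C; H2O
Reagents that add atoms: dichloromethyl methyl ether, COC(Cl)Cl; water, O
Why: Rieche formylation; the only free arene position (C8) is ortho to one methoxy group and para to the other, so electrophilic substitution has no regiochemical alternative.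

Step 9
Reactants: 16 methacrolein; 17 trimethyl phosphonoacetate
Product: 18 methyl (2E)-4-methylpenta-2,4-dienoate
Conditions: NaH, THF, 0 °C to rt
Reagents that add atoms: none
Why: Horner–Wadsworth–Emmons olefination; the stabilised phosphonate anion gives the E enoate, which fixes the trans relation of ester and isopropenyl group that step 10 transfers to C6 and C5.

Step 10
Reactants: 15 racemic 7,9-dimethoxy-5-methyl-8-(propan-2-yl)-2,3,4,5-tetrahydro-1-benzoxepine-6-carbaldehyde; 18 methyl (2E)-4-methylpenta-2,4-dienoate
Product: 20 methyl (5S,6R,7R,10S)-3,11-epoxy-7-hydroxy-12,14-dimethoxy-3,4-seco-abieta-4(18),8,11,13-tetraene-6-carboxylate, via titanium-bound dienol 19 (not isolated)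
Conditions: Ti(OiPr)4 (3 equiv), (R,R)-TADDOL (1.5 equiv), 18 (3 equiv), toluene (degassed), hν 366 nm, rt
Reagents that add atoms: none
Why: Excitation of the aryl aldehyde is followed by 1,5-hydrogen transfer from the tertiary benzylic C10–H to the carbonyl oxygen and decay of the biradical to the hydroxy-ortho-quinodimethane 19, which Ti(OiPr)4 holds through its oxygen together with the TADDOL ligand; the closest known reaction type is the Ti(OiPr)4-mediated photoenolisation Diels–Alder reaction of ortho-sec-alkyl benzaldehydes that forms benzylic quaternary carbons. Ring B closes by an intermolecular suprafacial [4+2] cycloaddition across the C5=C6 bond of 18, which forms C5–C10 and C6–C7 together and returns aromaticity to ring C. The ester carbonyl of 18 binds the same titanium as the dienol oxygen, which puts the ester carbon next to C7 (regiochemistry) and under the diene (endo), so the C6 ester ends cis to the C7 hydroxyl. C7 follows from the long-lived dienol with its oxygen outward. C10 follows from the oxepine ring, which makes the C9=C10 bond of 19 endocyclic and so holds C1 outward and the methyl group inward. C5 follows from the E geometry of 18: the isopropenyl group is trans to the ester, hence exo and cis to the inward methyl group, as in the target. The absolute sense comes from the TADDOL ligand on titanium, which shields one face of the planar dienol, and the racemic C10 of 15 is erased on enolisation. The step therefore needs endo addition, the ester next to the carbinol and attack on one face, secured by titanium chelation, the ether tether and the chiral diol respectively.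

Step 11
Reactants: 20 methyl (5S,6R,7R,10S)-3,11-epoxy-7-hydroxy-12,14-dimethoxy-3,4-seco-abieta-4(18),8,11,13-tetraene-6-carboxylate
Product: 21 methyl (5S,10S)-3,11-epoxy-12,14-dimethoxy-7-oxo-3,4-seco-abieta-4(18),8,11,13-tetraene-6-carboxylate (C6 epimers and enol form)
Conditions: Dess–Martin periodinane, CH2Cl2, 0 °C to rt
Reagents that add atoms: none
Why: Dess–Martin oxidation of the secondary benzylic alcohol under near-neutral conditions that spare the isopropenyl group and the electron-rich arene. C6 becomes epimerisable, which does not matter because it is a methylene after step 12.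

Step 12
Reactants: 21 methyl (5S,10S)-3,11-epoxy-12,14-dimethoxy-7-oxo-3,4-seco-abieta-4(18),8,11,13-tetraene-6-carboxylate
Product: 22 (5S,10S)-3,11-epoxy-12,14-dimethoxy-3,4-seco-abieta-4(18),8,11,13-tetraen-7-one
Conditions: LiCl, H2O, DMSO, 140 °C
Reagents that add atoms: none
Why: Krapcho dealkoxycarbonylation; chloride attacks the ester methyl group and the β-keto carboxylate loses carbon dioxide. The medium is close to neutral, and C5 is not enolisable, so its configuration is untouched.

Step 13
Reactants: 22 (5S,10S)-3,11-epoxy-12,14-dimethoxy-3,4-seco-abieta-4(18),8,11,13-tetraen-7-one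
Product: 23 (5S,10S)-3-hydroxy-12-methoxy-3,4-seco-abieta-4(18),8,12-triene-7,11,14-trione
Conditions: (NH4)2Ce(NO3)6, MeCN/H2O, 0 °C
Reagents that add atoms: water, O
Why: Oxidative dealkylation of a para-dialkoxyarene by tetravalent cerium; water attacks the radical cation at C11 and C14, methanol leaves from C14 and the ring oxygen stays on C3 as the hydroxyl, as in the opening of chroman ethers to hydroxyalkyl quinones. The para pair is oxidised in preference to the ortho pair, and the C12 methoxy group survives as a vinylogous ester.

Step 14
Reactants: 23 (5S,10S)-3-hydroxy-12-methoxy-3,4-seco-abieta-4(18),8,12-triene-7,11,14-trione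
Product: 25 (5S,10S)-11,14-dihydroxy-12-methoxy-7-oxo-3,4-seco-abieta-4(18),8,11,13-tetraen-3-oic acid, via quinone acid 24 (not isolated)
Conditions: TEMPO (cat.), PhI(OAc)2, MeCN/H2O, rt; then aq Na2S2O4, EtOAc, rt, Ar
Reagents that add atoms: water, O
Why: Oxoammonium-mediated oxidation takes the primary alcohol through the aldehyde hydrate to the acid without touching the alkene or the quinone. The dithionite work-up then reduces the quinone to the hydroquinone, so the air-sensitive product never meets base or oxidant.

## Compound list

1 | 1,3-dimethoxybenzene | COc1cccc(OC)c1 | starting material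
2 | acetone | CC(C)=O | starting material
3 | 2,6-dimethoxyphenyllithium | [Li]c1c(OC)cccc1OC | intermediate (not isolated)
4 | 2-(2,6-dimethoxyphenyl)propan-2-ol | CC(C)(O)c1c(OC)cccc1OC | intermediate
5 | 1,3-dimethoxy-2-(propan-2-yl)benzene | CC(C)c1c(OC)cccc1OC | intermediate
6 | [2,4-dimethoxy-3-(propan-2-yl)phenyl]lithium | [Li]c1ccc(OC)c(C(C)C)c1OC | intermediate (not isolated)
7 | dimethyl [2,4-dimethoxy-3-(propan-2-yl)phenyl]boronate | COB(OC)c1ccc(OC)c(C(C)C)c1OC | intermediate (not isolated)
8 | 2,4-dimethoxy-3-(propan-2-yl)phenol | Oc1ccc(OC)c(C(C)C)c1OC | intermediate
9 | 1,3-dimethoxy-4-(methoxymethoxy)-2-(propan-2-yl)benzene | COCOc1ccc(OC)c(C(C)C)c1OC | intermediate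
10 | 5-chloropentan-2-one | CC(=O)CCCCl | starting material
11 | [3,5-dimethoxy-2-(methoxymethoxy)-4-(propan-2-yl)phenyl]lithium | [Li]c1cc(OC)c(C(C)C)c(OC)c1OCOC | intermediate (not isolated)
12 | racemic 5-chloro-2-[3,5-dimethoxy-2-(methoxymethoxy)-4-(propan-2-yl)phenyl]pentan-2-ol | CC(O)(CCCCl)c1cc(OC)c(C(C)C)c(OC)c1OCOC | intermediate
13 | racemic 6-(5-chloropentan-2-yl)-2,4-dimethoxy-3-(propan-2-yl)phenol | CC(CCCCl)c1cc(OC)c(C(C)C)c(OC)c1O | intermediate
14 | racemic 7,9-dimethoxy-5-methyl-8-(propan-2-yl)-2,3,4,5-tetrahydro-1-benzoxepine | CC1CCCOc2c(OC)c(C(C)C)c(OC)cc21 | intermediate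
15 | racemic 7,9-dimethoxy-5-methyl-8-(propan-2-yl)-2,3,4,5-tetrahydro-1-benzoxepine-6-carbaldehyde | CC1CCCOc2c(OC)c(C(C)C)c(OC)c(C=O)c21 | intermediate
16 | methacrolein (2-methylprop-2-enal) | C=C(C)C=O | starting material
17 | trimethyl phosphonoacetate | COC(=O)CP(=O)(OC)OC | starting material
18 | methyl (2E)-4-methylpenta-2,4-dienoate | C=C(C)/C=C/C(=O)OC | intermediate
19 | [7,9-dimethoxy-5-methyl-8-(propan-2-yl)-3,4-dihydro-1-benzoxepin-6(2H)-ylidene]methanol, hydroxyl outward (on the side of the C7 methoxy carbon of the benzoxepine), held on titanium in the flask | O/C=C1\C(OC)=C(C(C)C)C(OC)=C2OCCCC(C)=C12 | intermediate (not isolated)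
20 | methyl (5S,6R,7R,10S)-3,11-epoxy-7-hydroxy-12,14-dimethoxy-3,4-seco-abieta-4(18),8,11,13-tetraene-6-carboxylate (C6 ester cis to C7 hydroxyl and to C1; C5 isopropenyl cis to C20 methyl) | C=C(C)[C@@H]1[C@@H](C(=O)OC)[C@@H](O)c2c(OC)c(C(C)C)c(OC)c3OCCC[C@]1(C)c23 | intermediate
21 | methyl (5S,10S)-3,11-epoxy-12,14-dimethoxy-7-oxo-3,4-seco-abieta-4(18),8,11,13-tetraene-6-carboxylate (C6 epimers and enol form) | C=C(C)[C@@H]1C(C(=O)OC)C(=O)c2c(OC)c(C(C)C)c(OC)c3OCCC[C@]1(C)c23 | intermediate
22 | (5S,10S)-3,11-epoxy-12,14-dimethoxy-3,4-seco-abieta-4(18),8,11,13-tetraen-7-one | C=C(C)[C@@H]1CC(=O)c2c(OC)c(C(C)C)c(OC)c3OCCC[C@]1(C)c23 | intermediate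
23 | (5S,10S)-3-hydroxy-12-methoxy-3,4-seco-abieta-4(18),8,12-triene-7,11,14-trione | C=C(C)[C@@H]1CC(=O)C2=C(C(=O)C(OC)=C(C(C)C)C2=O)[C@@]1(C)CCCO | intermediate
24 | (5S,10S)-12-methoxy-7,11,14-trioxo-3,4-seco-abieta-4(18),8,12-trien-3-oic acid | C=C(C)[C@@H]1CC(=O)C2=C(C(=O)C(OC)=C(C(C)C)C2=O)[C@@]1(C)CCC(=O)O | intermediate (not isolated)
25 | (5S,10S)-11,14-dihydroxy-12-methoxy-7-oxo-3,4-seco-abieta-4(18),8,11,13-tetraen-3-oic acid, that is 3-[(1S,2S)-5,8-dihydroxy-7-methoxy-1-methyl-4-oxo-6-(propan-2-yl)-2-(prop-1-en-2-yl)-1,2,3,4-tetrahydronaphthalen-1-yl]propanoic acid | C=C(C)[C@@H]1CC(=O)c2c(O)c(C(C)C)c(OC)c(O)c2[C@@]1(C)CCC(=O)O | target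

## Step count and least certain steps

Total: 14 steps. Longest linear sequence: 13 steps (steps 1–8 and 10–14); step 9 is a one-step side branch.

**Step 10 (key step).** Three things may go wrong.

- The cycloaddition at the tetrasubstituted dienol terminus may be slow with a β-branched dienoate. The dienol would then be lost by [1,5]-hydrogen shift from the inward methyl group or by return to the aldehyde.
- Triplet energy transfer from the excited aldehyde to the dienoate may isomerise its C5=C6 bond and erode the C5 configuration.
- A monodentate ester is held loosely by the Ti(OiPr)4/TADDOL complex, so face selection may be weak. Isopropoxide may also exchange with the methyl esters.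

The fallback moves face control to a covalent auxiliary on a two-point-binding dienophile. From 16, phosphonate olefination with the phosphonoacetyl derivative of enantiopure 4-benzyl-1,3-oxazolidin-2-one (LiCl, DBU) gives the dienoyl imide 4-benzyl-3-[(2E)-4-methylpenta-2,4-dienoyl]-1,3-oxazolidin-2-one F1. Irradiation of 15 with Ti(OiPr)4 and F1 should give the imide adduct F2. The imide binds titanium through both carbonyls and is more electrophilic, and the auxiliary selects the face. Whichever enantiomer of the auxiliary delivers the (5S,6R,7R,10S) adduct is chosen, going by the observed sense. Methanolysis (MeOMgBr, MeOH, 0 °C) returns to 20.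

**Step 13.** Oxidation may occur at the ortho pair O11/O12 instead of the para pair. The isopropenyl group may be attacked. Conversion may be slow because the aryl ketone lowers the electron density of ring C. The fallback changes the oxidation to that of a para-alkoxyphenol. From 22, BCl3 (CH2Cl2, −78 °C) cleaves only the methyl ether peri to the ketone, through chelation, giving the 14-hydroxy compound F3. PhI(OAc)2 in aqueous MeCN then oxidises this phenol, with the same opening of the ether ring, to 23.

**Step 5.** The aryllithium may deprotonate the ketone. The resulting enolate closes to a cyclopropyl ketone and the arene is returned. The fallback avoids an enolisable ketone at the addition stage. Aryllithium 11 (from 9) is acylated with 4-chloro-N-methoxy-N-methylbutanamide to give the chloro ketone F4. Methylenation with Cp2TiMe2 (toluene, 65 °C) gives the alkene F5. Treatment with Et3SiH and CF3CO2H protonates the alkene to the same benzylic cation and removes the acetal, returning to 13.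

**Step 7.** Closure of the seven-membered ring by a phenoxide flanked on both sides may be slower than intermolecular alkylation. The fallback closes the same bond by redox dehydration of an alcohol. From 12, NaH in THF closes the chloro alkoxide to the oxolane F6. Et3SiH and CF3CO2H open it reductively and remove the acetal to give the phenol alcohol F7. A Mitsunobu reaction (PPh3, DIAD, THF, high dilution) then gives 14.

**Step 8.** Formylation at the position between a methoxy group and the oxepine carbon may be slow, and TiCl4 may cleave a methyl ether next to the new aldehyde. The fallback is anionic. From 14, NBS in MeCN brominates the only free position to give the bromide F8. Bromine–lithium exchange (nBuLi, THF, −78 °C) and DMF return to 15.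

## Further compounds

F1 | step 10 | 4-benzyl-3-[(2E)-4-methylpenta-2,4-dienoyl]-1,3-oxazolidin-2-one (one enantiomer; the auxiliary is written without its configuration here and in F2) | C=C(C)/C=C/C(=O)N1C(=O)OCC1Cc1ccccc1
F2 | step 10 | 4-benzyl-3-{[(5S,6R,7R,10S)-3,11-epoxy-7-hydroxy-12,14-dimethoxy-3,4-seco-abieta-4(18),8,11,13-tetraen-6-yl]carbonyl}-1,3-oxazolidin-2-one | C=C(C)[C@@H]1[C@@H](C(=O)N4C(=O)OCC4Cc5ccccc5)[C@@H](O)c2c(OC)c(C(C)C)c(OC)c3OCCC[C@]1(C)c23
F3 | step 13 | (5S,10S)-3,11-epoxy-14-hydroxy-12-methoxy-3,4-seco-abieta-4(18),8,11,13-tetraen-7-one | C=C(C)[C@@H]1CC(=O)c2c(O)c(C(C)C)c(OC)c3OCCC[C@]1(C)c23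
F4 | step 5 | 4-chloro-1-[3,5-dimethoxy-2-(methoxymethoxy)-4-(propan-2-yl)phenyl]butan-1-one | O=C(CCCCl)c1cc(OC)c(C(C)C)c(OC)c1OCOC
F5 | step 5 | 1-(5-chloropent-1-en-2-yl)-3,5-dimethoxy-2-(methoxymethoxy)-4-(propan-2-yl)benzene | C=C(CCCCl)c1cc(OC)c(C(C)C)c(OC)c1OCOC
F6 | step 7 | racemic 2-[3,5-dimethoxy-2-(methoxymethoxy)-4-(propan-2-yl)phenyl]-2-methyloxolane | CC1(CCCO1)c1cc(OC)c(C(C)C)c(OC)c1OCOC
F7 | step 7 | racemic 6-(5-hydroxypentan-2-yl)-2,4-dimethoxy-3-(propan-2-yl)phenol | CC(CCCO)c1cc(OC)c(C(C)C)c(OC)c1O
F8 | step 8 | racemic 6-bromo-7,9-dimethoxy-5-methyl-8-(propan-2-yl)-2,3,4,5-tetrahydro-1-benzoxepine | CC1CCCOc2c(OC)c(C(C)C)c(OC)c(Br)c21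
A1 | alternative 1 | (4R)-4-tert-butyl-2-[1-allyl-4,5,7,8-tetramethoxy-6-(propan-2-yl)-2-(prop-1-en-2-yl)-1,2-dihydronaphthalen-1-yl]-4,5-dihydro-1,3-oxazole (configuration as in the SMILES) | CC(C)(C)[C@@H]1COC(=N1)[C@]3(CC=C)[C@H](C(C)=C)C=C(OC)c2c(OC)c(C(C)C)c(OC)c(OC)c23
A2 | alternative 1 | (4R)-4-tert-butyl-2-[4,5,7,8-tetramethoxy-6-(propan-2-yl)naphthalen-1-yl]-4,5-dihydro-1,3-oxazole | CC(C)(C)[C@@H]1COC(=N1)c3ccc(OC)c2c(OC)c(C(C)C)c(OC)c(OC)c23
A3 | alternative 2 | 8-[3-(tert-butyldimethylsilyloxy)propyl]-2-methoxy-8-methyl-3-(propan-2-yl)-7-(prop-1-en-2-yl)-5,6,7,8-tetrahydronaphthalene-1,4-diol (abietane 5S,10S) | Oc1c(C(C)C)c(OC)c(O)c2c1CC[C@@H](C(C)=C)[C@]2(C)CCCO[Si](C)(C)C(C)(C)C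
A4 | alternative 2 | 4-{6-[3-(tert-butyldimethylsilyloxy)propyl]-6-methyl-5-(prop-1-en-2-yl)cyclohex-1-en-1-yl}-4-hydroxy-3-methoxy-2-(propan-2-yl)cyclobut-2-en-1-one (ring B centres as in A3; carbinol centre undefined) | O=C1C(C(C)C)=C(OC)C1(O)C2=CCC[C@@H](C(C)=C)[C@]2(C)CCCO[Si](C)(C)C(C)(C)C
A5 | alternative 3 | methyl 3-[3-hydroxy-5,7,8-trimethoxy-1-methyl-4-oxo-6-(propan-2-yl)-2-(prop-1-en-2-yl)-1,2,3,4-tetrahydronaphthalen-1-yl]propanoate (abietane 5S,10S; C6 hydroxyl as in the SMILES) | C=C(C)[C@@H]1[C@@H](O)C(=O)c2c(OC)c(C(C)C)c(OC)c(OC)c2[C@@]1(C)CCC(=O)OC
A6 | alternative 3 | methyl 4,6-dimethyl-4-[2,3,5-trimethoxy-6-(oxoacetyl)-4-(propan-2-yl)phenyl]hept-5-enoate (C4 as in the SMILES) | O=CC(=O)c1c(OC)c(C(C)C)c(OC)c(OC)c1[C@@](C=C(C)C)(C)CCC(=O)OC
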